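Counting every dissolved G as L.Q is the trap here, for each L stands at a fork.

G 0.050 M; Q 0.0525 M; time 80 s

1. the L.Q standing at 80 s, as a percentage of the G charged
2. the change that raises the amount of L.Q at 80 s, in percent of the G charged most ("none" if none brings more than 2 percentage points) (larch / elm / cedar / none)
3. amount of L.Q at 80 s, in percent of the G charged, after elm

- larch: doubling the dissolution coefficient of step 4, all else as stated
- elm: doubling the solubility in step 4, all else as stated
- cedar: doubling the amount of Q, all else as stated

    2 L → L2 (k1 = 2.5 L mol⁻¹ s⁻¹)
    L.Q ⇌ X (K2 = 3.1, k2 = 0.0058 s⁻¹)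
    L → Z (k3 = 0.13 s⁻¹)
    G ⇌ L, rate k4*(cs4 - [L]) while solid is left; crystals form when [L] > cs4 (cs4 = 42 mM, k4 = 0.012 s⁻¹)
    L + Q → L.Q (k5 = 4.4 L mol⁻¹ s⁻¹)

For the next person at the bench: the flask holds solid G, which feeds L at the dissolution coefficient 0.012 s⁻¹ times the gap below the solubility 42 mM, and Q. L goes on to L.Q or to Z, and L.Q passes on to X with a forward half-life of 120 s. L should stand near 1.40 mM, far below the solubility, so the feed stays close to 0.012 s⁻¹ times 42 mM, and pairing of L pulls less than Q does. One L therefore has the chance φ = q/(q + z) of reaching Q, the fork share (a selectivity): q is 4.4 L mol⁻¹ s⁻¹ times [Q], z is 0.13 s⁻¹, and φ at the charge is 64.0%.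

Feed by the asked time: at most 80.6% of G, so some G stays solid.
Q at 40.0 s: 0.0396 M, so φ = 57.3%.
L.Q plus X: 46.2% of G.
L.Q, after a mean age of 40.0 s: 36.6%.

Elm and larch each double the opening feed, at which the charge of 0.050 M of G lasts about 49.6 s, and the same lines give 40.1%. Cedar gives 48.0%, more than either. L.Q is not to be left standing past 80 s, which is already 66.7% of its forward half-life.

The forecast said 34% where the lines above give 36.6%, said 40.3% after elm where they give 40.1%, and named cedar as the best change, noting for the flask as charged that “G is not exhausted”. The simulation gives 34.1%, gives 40.2% after elm, and has cedar as the best change, with gains of 12 percentage points for cedar, 6.3 points for larch and 6.1 points for elm.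

In the flask, Q stands at 59.8% of its charge at 80.0 s, so φ there is 51.5%, and its mean with the charge value is 57.8%; L.Q and X together hold 58.1% of what L.Q, X and Z share. In a neighbouring flask, the same but with 0.013 M of Q, φ starts at 30.6% and ends at 15.8%, a mean of 23.2%. There L.Q and X hold 22.8% of that sum, and Z stands at 50.6%.

All constants come from no measurement.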